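The route rests on cutting ring C away from ring A at O1–C8a and C4–C4a (flavan numbering). Both bonds are made in one operation by annulating an aryne (triple bond C4a≡C8a of ring A, C8 prenyl already in place) with an enantiopure γ-chloro alkoxide that carries O1, C2, C3, C4 and ring B. Oxygen adds to C8a, and the aryl anion left at C4a displaces chloride. The step exploits the C5 methoxy group beside C4a, which polarises the triple bond so that oxygen attacks C8a only. The aryne precursor is a fluoroarene lithiated between F and OMe. The C2 stereocentre comes from a CBS reduction and is never touched afterwards.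

Key step: step 6

Remark on the chemistry: ring A is the benzo ring, ring B the 2-aryl group, ring C the pyran ring. CIP analysis of the target SMILES gives the 2R configuration. Compounds 1, 3, 6 and 8 are assumed to be commercially available.

Step 1
Reactants: 1 3-fluoro-5-methoxyphenol
Product: 2 1-fluoro-3-methoxy-5-(methoxymethoxy)benzene
Conditions: NaH, MOMCl, DMF, 0 °C to rt
Reagents that add atoms: chloromethyl methyl ether (MOMCl), COCCl
Why: Williamson-type O-alkylation of the sodium phenoxide protects the future O7 phenol as an acetal that survives organolithiums and serves as the chelating director in step 2.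

Step 2
Reactants: 2 1-fluoro-3-methoxy-5-(methoxymethoxy)benzene; 3 1-bromo-3-methylbut-2-ene (prenyl bromide)
Product: 5 1-fluoro-5-methoxy-3-(methoxymethoxy)-2-(3-methylbut-2-en-1-yl)benzene, via aryllithium 4 (not isolated)
Conditions: n-BuLi, THF, −78 °C, 1 h; CuBr·SMe2 (10 mol %), 3, −78 to −40 °C
Reagents that add atoms: none
Why: Directed ortho-metalation should remove the proton between F and OMOM, the only site that combines the strongest acidifying group with the chelating acetal, and copper-catalysed allylic substitution at the primary carbon of 3, below the temperature of LiF loss, gives the linear prenyl arene.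

Step 3
Reactants: 6 3-bromo-5-methoxyphenol
Product: 7 1-bromo-3-methoxy-5-(methoxymethoxy)benzene
Conditions: NaH, MOMCl, DMF, 0 °C to rt
Reagents that add atoms: chloromethyl methyl ether (MOMCl), COCCl
Why: The same Williamson-type MOM protection is applied to the ring B phenol so that both phenols can be released together at the end.

Step 4
Reactants: 7 1-bromo-3-methoxy-5-(methoxymethoxy)benzene; 8 3-chloropropanoyl chloride
Product: 11 3-chloro-1-[3-methoxy-5-(methoxymethoxy)phenyl]propan-1-one, via aryllithium 9 (not isolated), via arylzinc chloride 10 (not isolated)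
Conditions: n-BuLi, THF, −78 °C; ZnCl2, −78 to 0 °C; 8, Pd(PPh3)4 (3 mol %), 0 °C to rt
Reagents that add atoms: none
Why: Bromine–lithium exchange, transmetalation to zinc and Negishi acylation under zerovalent palladium catalysis stop at the ketone, and the weakly basic arylzinc should not eliminate HCl from the β-chloro ketone.

Step 5
Reactants: 11 3-chloro-1-[3-methoxy-5-(methoxymethoxy)phenyl]propan-1-one
Product: 12 (1R)-3-chloro-1-[3-methoxy-5-(methoxymethoxy)phenyl]propan-1-ol
Conditions: (S)-2-methyl-CBS-oxazaborolidine (10 mol %), BH3·SMe2, THF, −20 °C; MeOH quench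
Reagents that add atoms: none
Why: In this Corey–Bakshi–Shibata reduction the (S)-oxazaborolidine·BH3 complex binds the ketone anti to the large aryl group and delivers hydride to the Si face, which sets the future C2 as R, as is established for 3-chloropropiophenones.

Step 6
Reactants: 5 1-fluoro-5-methoxy-3-(methoxymethoxy)-2-(3-methylbut-2-en-1-yl)benzene; 12 (1R)-3-chloro-1-[3-methoxy-5-(methoxymethoxy)phenyl]propan-1-ol
Product: 17 (2R)-5-methoxy-2-[3-methoxy-5-(methoxymethoxy)phenyl]-7-(methoxymethoxy)-8-(3-methylbut-2-en-1-yl)-3,4-dihydro-2H-chromene, via potassium alkoxide 13 (not isolated), via aryllithium 14 (not isolated), via aryne 15 (not isolated), via arylpotassium adduct 16 (not isolated)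
Conditions: flask A: 12 (2 equiv), KH, THF, 0 °C, then −15 °C; flask B: 5, s-BuLi (1.0 equiv), THF, −78 °C, 1 h; B into A by cannula over 1 h at −15 °C, then rt, 3 h
Reagents that add atoms: none
Why: Proposed new method: aryllithium 14 loses LiF on entering the warmer solution and gives aryne 15, the proton-free potassium alkoxide 13 adds through oxygen to C8a, and the C4a carbanion 16 displaces the primary chloride at C4, so that O1–C8a and C4–C4a form in one operation. The closest known reaction types are the addition of sodium or potassium alkoxides to 3-alkoxyarynes, aryne annulations in which the aryl anion born from a heteroatom addition is trapped by an internal electrophile, and the Parham cyclialkylation of aryllithiums bearing an ω-haloalkyl chain; their merger with an aliphatic γ-chloro alkoxide has not been shown. Ring C closes in the 6-exo-tet mode. No new stereocentre is formed, and C2 keeps its R configuration because neither its C–O bond nor its C–H bond is broken. The regioselectivity needed (O at C8a, C at C4a) is secured by the C5 methoxy group, whose inductive pull distorts the triple bond so that C8a is the more linear, more electrophilic end and the charge develops at C4a, flanked by the oxygen-bearing carbons C5 and C8a, whereas the C8 prenyl group only adds moderate bulk and should not override this bias. Chemoselectivity rests on slow inverse addition of 14 into an excess of 13, which keeps 14 dilute so that its own addition to 15 is suppressed, and on the slow 4-exo-tet oxetane closure of 13 below 0 °C.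

Step 7
Reactants: 17 (2R)-5-methoxy-2-[3-methoxy-5-(methoxymethoxy)phenyl]-7-(methoxymethoxy)-8-(3-methylbut-2-en-1-yl)-3,4-dihydro-2H-chromene
Product: 18 (2R)-2-(3-hydroxy-5-methoxyphenyl)-5-methoxy-8-(3-methylbut-2-en-1-yl)-3,4-dihydro-2H-chromen-7-ol (CNP0389420.1)
Conditions: HCl (3 M aq), MeOH, 40 °C
Reagents that add atoms: none
Why: Acid-catalysed transacetalisation of both aryl MOM acetals to dimethoxymethane frees the two phenols, while the methyl ethers and the C2–O1 benzylic ether (ring B offers only meta oxygen donors) should stay intact under such mild acid.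

Compound list
1 | 3-fluoro-5-methoxyphenol | COc1cc(O)cc(F)c1 | starting material
2 | 1-fluoro-3-methoxy-5-(methoxymethoxy)benzene | COCOc1cc(OC)cc(F)c1 | intermediate
3 | 1-bromo-3-methylbut-2-ene (prenyl bromide) | CC(C)=CCBr | starting material
4 | [2-fluoro-4-methoxy-6-(methoxymethoxy)phenyl]lithium | COCOc1cc(OC)cc(F)c1[Li] | intermediate
5 | 1-fluoro-5-methoxy-3-(methoxymethoxy)-2-(3-methylbut-2-en-1-yl)benzene | COCOc1cc(OC)cc(F)c1CC=C(C)C | intermediate
6 | 3-bromo-5-methoxyphenol | COc1cc(O)cc(Br)c1 | starting material
7 | 1-bromo-3-methoxy-5-(methoxymethoxy)benzene | COCOc1cc(OC)cc(Br)c1 | intermediate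
8 | 3-chloropropanoyl chloride | O=C(Cl)CCCl | starting material
9 | [3-methoxy-5-(methoxymethoxy)phenyl]lithium | COCOc1cc(OC)cc([Li])c1 | intermediate
10 | chloro[3-methoxy-5-(methoxymethoxy)phenyl]zinc | COCOc1cc(OC)cc([Zn]Cl)c1 | intermediate
11 | 3-chloro-1-[3-methoxy-5-(methoxymethoxy)phenyl]propan-1-one | COCOc1cc(OC)cc(C(=O)CCCl)c1 | intermediate
12 | (1R)-3-chloro-1-[3-methoxy-5-(methoxymethoxy)phenyl]propan-1-ol | COCOc1cc(OC)cc([C@@H](CCCl)O)c1 | intermediate
13 | potassium (1R)-3-chloro-1-[3-methoxy-5-(methoxymethoxy)phenyl]propan-1-olate | COCOc1cc(OC)cc([C@@H](CCCl)O[K])c1 | intermediate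
14 | [2-fluoro-6-methoxy-4-(methoxymethoxy)-3-(3-methylbut-2-en-1-yl)phenyl]lithium | COCOc1cc(OC)c([Li])c(F)c1CC=C(C)C | intermediate
15 | 3-methoxy-5-(methoxymethoxy)-6-(3-methylbut-2-en-1-yl)benzyne (1,2-didehydrobenzene, triple bond C4a≡C8a) | COC1=CC(OCOC)=C(CC=C(C)C)C#C1 | intermediate
16 | [2-{(1R)-3-chloro-1-[3-methoxy-5-(methoxymethoxy)phenyl]propoxy}-6-methoxy-4-(methoxymethoxy)-3-(3-methylbut-2-en-1-yl)phenyl]potassium | COCOc1cc(OC)c([K])c(O[C@H](CCCl)c2cc(OC)cc(OCOC)c2)c1CC=C(C)C | intermediate
17 | (2R)-5-methoxy-2-[3-methoxy-5-(methoxymethoxy)phenyl]-7-(methoxymethoxy)-8-(3-methylbut-2-en-1-yl)-3,4-dihydro-2H-chromene | COCOc1cc(OC)cc([C@H]2CCc3c(OC)cc(OCOC)c(CC=C(C)C)c3O2)c1 | intermediate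
18 | (2R)-2-(3-hydroxy-5-methoxyphenyl)-5-methoxy-8-(3-methylbut-2-en-1-yl)-3,4-dihydro-2H-chromen-7-ol | COc1cc(O)cc([C@H]2CCc3c(OC)cc(O)c(CC=C(C)C)c3O2)c1 | target

Total step count: 7.
Longest linear sequence: 5 steps (steps 3, 4, 5, 6 and 7).

Steps most likely to fail

Step 6 (the labelled step). Several processes could compete:
- addition of unreacted aryllithium to the aryne;
- hydride transfer from the carbinol C–H of the alkoxide to the aryne;
- proton capture by the C4a anion before ring closure;
- early oxetane closure of the alkoxide;
- lithiation of 5 at C6 or at the benzylic–allylic CH2.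

The fallback makes the two bonds one after the other with known chemistry. It sets out from 12 and 5 and comes back at 17. Compound 12 is closed with KOtBu in THF (Williamson 4-exo-tet closure, stereocentre untouched) to (2R)-2-[3-methoxy-5-(methoxymethoxy)phenyl]oxetane F1. Aryllithium 14, made from 5 with s-BuLi and held at −78 °C where it keeps its fluoride, opens F1 at the unsubstituted CH2–O carbon under BF3·OEt2 activation. This gives (1R)-3-[2-fluoro-6-methoxy-4-(methoxymethoxy)-3-(3-methylbut-2-en-1-yl)phenyl]-1-[3-methoxy-5-(methoxymethoxy)phenyl]propan-1-ol F2. The potassium alkoxide of F2 (KH, THF/DMPU, 60–80 °C) then closes O1–C8a by intramolecular SNAr on the fluoride. The two meta oxygen substituents help this closure, and no aryne escape is possible because both ortho positions are substituted. The product is 17.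

Step 2. The lithiation may show poor site selectivity among three doubly flanked ring positions, or LiF may be lost before alkylation. The fallback replaces metalation by a sigmatropic transfer. It sets out from 1 and comes back at 5. Phenol 1 is O-alkylated with tert-butyl (2-methylbut-3-en-2-yl) carbonate under Pd(PPh3)4 catalysis (Tsuji–Trost type reverse O-prenylation; the aryl fluoride is inert) to 1-fluoro-3-methoxy-5-[(2-methylbut-3-en-2-yl)oxy]benzene F3. Heating in N,N-diethylaniline at about 140 °C triggers the aromatic Claisen rearrangement. This should favour the ortho carbon next to the electron-withdrawing F and para to OMe, and give 3-fluoro-5-methoxy-2-(3-methylbut-2-en-1-yl)phenol F4. NaH/MOMCl then gives 5.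

Step 7. During acetal cleavage the liberated O7 phenol may add to the prenyl double bond under acid catalysis, or the alkene may be hydrated. The fallback exchanges the protecting groups under buffered, non-acidic conditions and finishes with fluoride. It sets out from 17 and comes back at 18. TESOTf with 2,2'-bipyridyl in CH2Cl2 at 0 °C converts both aryl MOM ethers into aryl silyl ethers. This gives (2R)-5-methoxy-2-[3-methoxy-5-(triethylsilyloxy)phenyl]-8-(3-methylbut-2-en-1-yl)-7-(triethylsilyloxy)-3,4-dihydro-2H-chromene F5. TBAF buffered with AcOH in THF at 0 °C then releases 18.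

Further compounds
F1 | step 6 | (2R)-2-[3-methoxy-5-(methoxymethoxy)phenyl]oxetane | COCOc1cc(OC)cc([C@H]2CCO2)c1
F2 | step 6 | (1R)-3-[2-fluoro-6-methoxy-4-(methoxymethoxy)-3-(3-methylbut-2-en-1-yl)phenyl]-1-[3-methoxy-5-(methoxymethoxy)phenyl]propan-1-ol | COCOc1cc(OC)cc([C@@H](CCc2c(OC)cc(OCOC)c(CC=C(C)C)c2F)O)c1
F3 | step 2 | 1-fluoro-3-methoxy-5-[(2-methylbut-3-en-2-yl)oxy]benzene | COc1cc(F)cc(OC(C)(C)C=C)c1
F4 | step 2 | 3-fluoro-5-methoxy-2-(3-methylbut-2-en-1-yl)phenol | COc1cc(O)c(CC=C(C)C)c(F)c1
F5 | step 7 | (2R)-5-methoxy-2-[3-methoxy-5-(triethylsilyloxy)phenyl]-8-(3-methylbut-2-en-1-yl)-7-(triethylsilyloxy)-3,4-dihydro-2H-chromene | COc1cc(O[Si](CC)(CC)CC)cc([C@H]2CCc3c(OC)cc(O[Si](CC)(CC)CC)c(CC=C(C)C)c3O2)c1
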